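Ask first how much target a free catalyst that dies can make in 20 h, and which doubling buys most.

substrate 1.5 M; gas phase 160 mM (held); protic impurity 1.50 M; free catalyst 220 mM; time 20 h

    dissolved gas + protic impurity → quenched reagent (k1 = 0.21 M⁻¹ h⁻¹)
    gas phase ⇌ dissolved gas, rate k2*(csat - [dissolved gas]) (k2 = 1.4 h⁻¹, csat = 160 mM)
    free catalyst → spent catalyst (k3 = 0.21 h⁻¹)
    substrate + dissolved gas + free catalyst → free catalyst + target (k4 = 28 M⁻² h⁻¹)

- the target standing at 20 h, as a percentage of the substrate charged
- the change that raises the amount of target at 20 h, in percent of the substrate charged most ("none" if none brings more than 2 percentage points) (theta / delta / alpha / none)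
- amount of target at 20 h, in percent of the substrate charged, after delta

Write the balance of the free catalyst first: step 3 removes it and step 4 returns it whole, so its integral over the run is 61.9 M·min. Now take two ways to the yield. Hold [dissolved gas] at 160 mM, and that integral gives 99.0%. Count the gas instead, with step 2 at full pull for one catalyst lifetime, and you get 71.1%. They part by 28 percentage points.

The first way cheats: transfer closes half of any gap in 0.495 h, but as charged, step 4 halves [dissolved gas] in 0.075 h, which is faster than transfer. The second errs the other way: the run of 20 h is longer than the catalyst lifetime of 4.76 h, and gas goes on arriving after that lifetime.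

So merge them. Leave step 4 out of the balance of dissolved gas, hold protic impurity at its charge, and the level reckons to 0.131 M. Multiply that level by k4 and by the catalyst integral to get N = 3.77, the exposure number. Put [dissolved gas] at steady state, hold protic impurity at its charge, and take free catalyst over the conversion X as 0.5 of its charge. The balance becomes: ln(charged substrate over substrate left) + mX = N, where m = 2.69 is the price of gas starvation.

Try X = 80.0%: the left side is 3.76 against N of 3.77, so commit to that yield. Doubling the free catalyst doubles N and m and gives 92.5%. Doubling the saturation doubles N, leaves m as it is and gives 99.2%. Doubling k2 moves N to 4.16 and m to 1.48, which gives 93.7%. Back theta, higher than either.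

The forecast gives 81.5% (77% to 85%), 94% after delta (91% to 96.5%) and theta as best, holding that “doubling the saturation concentration doubles both the gas supply and the dissolved level”.

The flask gives 79.9%, and 92.5% after delta. Its best change is theta, worth 18 points, against 13 points for delta and 12 points for alpha.

Put 79.9% back into the balance: the left side reads 3.75 against N of 3.77. Free catalyst in this flask is down to 1.50% at 20.0 h, and the target reads 81.1% at 200 h. Now charge a neighbour flask with 0.055 M of free catalyst: N falls to 0.943 and m to 0.673, and the balance gives 46.7%. That neighbour flask reads 45.1% at 20.0 h, with 55% of its substrate left.

The rate constants are invented, and the outcome is calculated.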